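## The problem

The target (9) is a bichalcone in which two 2'-hydroxychalcone units, each ending in a 4-hydroxyphenyl ring (rings B and D), are held together by a diaryl ether oxygen that joins C5 of the methoxylated central ring A to C4 of the second central ring C, each central ring being numbered from its acyl-bearing carbon C1. The molecule has no stereocentre; its only stereochemical elements are the two E enone double bonds, which are under thermodynamic control when made by aldol condensation, so nothing has to relay stereochemical information. The task is therefore one of assembly and chemoselectivity: a diaryl ether must be made between two oxygenated arenes, two different aryl ketones must each be extended to an enone, and four phenols (two chelated to carbonyl groups, two free) must be carried with as little protection as possible. The delicate parts are the 2'-hydroxychalcones, which close to flavanones by intramolecular oxa-Michael addition in strong acid or on long exposure to base, the enones as Michael acceptors, and ring A, whose C2 hydroxyl and C5 aryloxy group form a hydroquinone-type pair that is easily oxidised once the phenol is free. The feature that opens the synthesis is that both central rings carry their hydroxyl at C2, directly beside the carbonyl-bearing C1, so that removing these two oxygens leaves two plain aryl methyl ketones whose carbonyl groups can steer a metal to exactly those ortho C–H bonds. The skeleton itself decides the site: on ring C the two ortho positions C2 and C6 are equivalent, and on ring A the C2–H bond has a hydrogen neighbour at C3 while the C6–H bond is wedged between the acetyl group at C1 and the aryloxy group at C5. Stripped of the two hydroxyls and the two arylidene arms, the core shrinks to the diketone 3, which one ether-forming step delivers from two commercial acetophenones.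

## Retrosynthesis

**9 ⇒ 8.** The last operation cuts no skeletal bond; it only frees the ring B and ring D phenols from two methoxymethyl ethers. Protection is confined to these two positions because a free 4-hydroxybenzaldehyde is deactivated as its phenoxide under the basic condensation, whereas the chelated C2 hydroxyls of rings A and C need no mask. The forward reaction must cleave two acetals with acid mild enough that neither 2'-hydroxychalcone closes to a flavanone.

**8 ⇒ 5 + 7 (7 ⇐ 6).** Both Cα=Cβ bonds are cut at once. Attaching preformed cinnamoyl units to the arenes by acylation would raise a regiochemical question on each ring, and an olefination would need a bis-phosphonate that is harder to reach than a diketone. The aldol condensation of a methyl ketone with a non-enolisable aldehyde gives only the E enone and can be run on both ketones in one flask, because the two arms are identical. The precursor 5 is a C17 diketone without any alkene, and the aldehyde 7 is one protection step from 6. The forward reaction must drive two condensations to completion in the presence of two free, chelated phenols.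

**5 ⇒ 3 (through 4).** The two C2–O bonds are cut. Carrying these oxygens from the start would demand a ring A building block with three differentiated oxygens and a ring C fluoride made less electrophilic by an ortho oxygen, together with extra protecting groups. Introducing them last on the core uses the two ketones, which are needed anyway, as directing groups, so no atom is added that does not end up in 9. The precursor 3 is simpler by two oxygens and has no phenol at all. The forward reaction, a palladium-catalysed ketone-directed C–H oxidation, must oxidise each ring exactly once, choose C2 over C6 on ring A, and keep the new oxygens masked (as the bis(trifluoroacetate) 4) until the oxidant is gone.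

**3 ⇒ 1 + 2.** The ether bond between the oxygen and C4 of ring C is cut. This side is chosen because ring C carries its acetyl group para to the ether carbon, so the activating group for a nucleophilic aromatic substitution is the very ketone the route needs later. Cutting on the ring A side would call for a copper-mediated coupling on an electron-rich halide. Both partners, the phenol 1 and the fluoride 2, are commercial. The forward reaction only requires that the phenoxide of 1 displaces fluoride faster than the methyl ketones self-condense.

## Roads not taken

**Alternative 1:** The cut takes ring A apart completely, through C5–C6, C1–C2 and C2–C3. In the forward direction the pentacarbonylchromium carbene complex A1, whose carbene carbon bears a 1-methoxyvinyl group and the finished, MOM-protected ring C chalcone as an aryloxy group, would combine with the terminal alkyne A2 and one of its own CO ligands in a Dötz benzannulation to give the ring A phenol A3.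
- Merits: the substitution pattern of ring A is dictated by the mechanism. The carbene carbon becomes C5, the CO carbon becomes the phenolic C2, and the larger alkyne substituent ends up at C1 beside the new hydroxyl. The C2 hydroxyl is born free while every other phenol is protected, and no oxidant ever meets an electron-rich ring.
- Weak points: aryloxy carbene complexes are much less robust than alkoxy ones and have to be made by low-temperature exchange. A1 contains an enone, a group that chromium carbenes can cyclopropanate. Chromium is stoichiometric. The alkyne arm must be carried at the silyl-protected alcohol level, so A3 holds a carbinol stereocentre made only to be destroyed and still needs desilylation, allylic oxidation and MOM removal. The chalcone inside A1 must first be built by the same condensation chemistry the chosen route uses.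
- Comparison: in regiochemical certainty on ring A this road is the better one. The chosen plan sets against it that sterics and electronics of ring A point to the same carbon as the directing group, and that five steps with a catalytic metal suffice, where this road would need well over twice as many and a stoichiometric organometallic.

**Alternative 2:** The cut is at the two C(=O)–Cα bonds. In the forward direction the bis-salicylaldehyde A4 would be heated with 4-ethynylphenyl acetate A5, [RhCl(cod)]2 and a bisphosphine. Each aldehyde C–H bond adds to monovalent rhodium with chelation by the neighbouring phenoxide, the acyl rhodium hydride adds across the alkyne, and reductive elimination gives the E enone, so that the diacetate A6 of the target would arise in one step.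
- Merits: full atom economy, no strong base, the C2 hydroxyls work as chelating handles instead of needing protection, and both arms are installed together.
- Weak points: terminal aryl alkynes are the difficult substrates of this reaction type, and the linear-versus-branched choice has to come out right twice. The 2'-hydroxy enone products can cyclise under the mildly basic rhodium conditions, and decarbonylation of the acyl rhodium species competes. A4 is not easier to reach than 5: it needs the same two C2 oxygens and, in addition, two formyl groups placed regioselectively on a diaryl ether. Acetate removal at the end meets the same flavanone hazard as step 5.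
- Comparison: on paper this end game is as short as the chosen one, more atom-economical, and avoids the separate aldehyde protection. The chosen plan sets against it the reliability and complete E and positional control of the Claisen–Schmidt condensation, and a core (3) that costs a single step.

**Alternative 3:** The cut goes through ring C at C1–C2 and C5–C6. In the forward direction the 1-methoxy-1-silyloxy-3-aryloxy diene A7, whose aryloxy group is ring A with its acetyl group masked as a dioxolane and its C2 hydroxyl as a MOM ether, would add to the alkyne of the cross-conjugated enynone A8. The cycloadduct aromatises by loss of methanol and loses silicon on work-up, giving the ring C chalcone A9.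
- Merits: the polarised diene fixes the orientation (its nucleophilic CH2 terminus bonds to the alkyne β-carbon), so the C2 hydroxyl and the C4 aryloxy group arrive in the right relation with one chalcone arm already in place. No metal is needed. The two arms are introduced separately, which would allow unsymmetrical analogues.
- Weak points: A7 is a hydrolytically labile ketene acetal, and its aryloxy part already requires a ring A with three differentiated oxygens, which is the very problem the C–H oxidation removes. A8 offers the diene three electrophilic positions, so Mukaiyama–Michael addition or reaction at the enone alkene can compete. After the cycloaddition A9 still needs ketal removal, a second Claisen–Schmidt condensation on a substrate that already holds a base-sensitive 2'-hydroxychalcone, and deprotection, with three kinds of protecting group in play.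
- Comparison: for analogues with two different arms this road is the better one. For 9, whose arms are identical, that differentiation buys nothing, and the chosen plan installs both hydroxyls and both arms pairwise in far fewer steps.

Key step: step 2

## Route

**Step 1**
Reactants: 1 3-hydroxy-4-methoxyacetophenone; 2 4-fluoroacetophenone
Product: 3 1-[3-(4-acetylphenoxy)-4-methoxyphenyl]ethan-1-one
Conditions: K2CO3, DMF, 130 °C
Reagents that add atoms: none
Why: Nucleophilic aromatic substitution by addition–elimination: the phenoxide of 1 adds to C4 of 2, the para-acetyl group stabilises the anionic σ-adduct, and fluoride leaves. A carbonate base at this temperature is standard for 4-fluoroacetophenone and tolerates the methyl ketones.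

**Step 2**
Reactants: 3 1-[3-(4-acetylphenoxy)-4-methoxyphenyl]ethan-1-one
Product: 5 1-[5-(4-acetyl-3-hydroxyphenoxy)-2-hydroxy-4-methoxyphenyl]ethan-1-one, via bis(trifluoroacetate) 4 (not isolated)
Conditions: Pd(O2CCF3)2 (10 mol %), K2S2O8 (4.4 equiv), CF3CO2H/(CF3CO)2O 9:1, 50 °C; then H2O, rt
Reagents that add atoms: trifluoroacetic acid, OC(=O)C(F)(F)F
Why: Ketone-directed ortho C–H hydroxylation of aryl ketones with a palladium catalyst and persulfate in trifluoroacetic acid is a known reaction type, run here on two acetophenone units of one molecule. Each carbonyl oxygen binds the electrophilic divalent palladium trifluoroacetate and delivers it to an ortho C–H bond, giving a five-membered palladacycle by concerted metalation–deprotonation. Persulfate oxidises the palladacycle to a tetravalent palladium trifluoroacetate, and C–O reductive elimination releases the aryl trifluoroacetate and returns divalent palladium. No ring is closed and no stereocentre is formed. The step needs site selectivity on ring A and a single oxidation on each ring: on ring A palladation should go to C2–H, which is para to the aryloxy oxygen and has a hydrogen neighbour, and not to C6–H, which lies between the acetyl and aryloxy groups, while on ring C the two ortho sites are equivalent. A second oxidation of either ring is held back because the first trifluoroacetoxy group twists and deactivates the ketone-bearing ring, and the anhydride co-solvent keeps both new oxygens masked as electron-poor esters in 4, so that the hydroquinone-type ring A never meets persulfate as a free phenol. Water on work-up cleaves the two labile aryl trifluoroacetates to 5, whose phenols are then chelated to the ketones. Running the oxidation before the enones exist removes vinylic C–H activation and alkene oxidation as competitors, and persulfate is preferred to hypervalent iodine oxidants, which attack electron-rich aryl ethers and ketone α-positions.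

**Step 3**
Reactants: 6 4-hydroxybenzaldehyde
Product: 7 4-(methoxymethoxy)benzaldehyde
Conditions: MOMCl, K2CO3, acetone, 0 °C to rt
Reagents that add atoms: chloromethyl methyl ether, COCCl
Why: Williamson-type O-alkylation of the phenoxide with a highly reactive α-chloro ether. The resulting acetal is stable to the hydroxide of step 4 and keeps the aldehyde electrophilic by preventing phenoxide formation.

**Step 4**
Reactants: 5 1-[5-(4-acetyl-3-hydroxyphenoxy)-2-hydroxy-4-methoxyphenyl]ethan-1-one; 7 4-(methoxymethoxy)benzaldehyde (2.4 equiv)
Product: 8 (E)-1-[2-hydroxy-5-(3-hydroxy-4-{(E)-3-[4-(methoxymethoxy)phenyl]acryloyl}phenoxy)-4-methoxyphenyl]-3-[4-(methoxymethoxy)phenyl]prop-2-en-1-one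
Conditions: KOH (50% aq.), EtOH, 0 °C to rt; then 1 M HCl, 0 °C, to pH 5
Reagents that add atoms: none
Why: Double Claisen–Schmidt condensation: excess hydroxide enolises both methyl ketones despite the neighbouring phenoxides, the enolates add to the non-enolisable aldehyde, and E1cB dehydration gives the conjugated enones. Both alkenes are E because elimination is reversible and the trans arrangement of aryl and acyl groups is strongly favoured.

**Step 5**
Reactants: 8 bis(methoxymethyl) ether of the target
Product: 9 (E)-1-[2-hydroxy-5-(3-hydroxy-4-[(E)-3-(4-hydroxyphenyl)acryloyl]phenoxy)-4-methoxyphenyl]-3-(4-hydroxyphenyl)prop-2-en-1-one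
Conditions: 3 M aq. HCl, MeOH, 60 °C, short reaction time
Reagents that add atoms: none
Why: Acid-catalysed acetal cleavage of the two aryl MOM ethers, with methanol taking up the formaldehyde unit. The methyl ether, the diaryl ether and the E enones are stable to dilute acid, and a brief exposure keeps flavanone closure of the chelated 2'-hydroxychalcones in check.

## Compound list

1 | 3-hydroxy-4-methoxyacetophenone | CC(=O)c1ccc(OC)c(O)c1 | starting material
2 | 4-fluoroacetophenone | CC(=O)c1ccc(F)cc1 | starting material
3 | 1-[3-(4-acetylphenoxy)-4-methoxyphenyl]ethan-1-one | CC(=O)c1ccc(OC)c(Oc2ccc(C(C)=O)cc2)c1 | intermediate
4 | 2-acetyl-5-[5-acetyl-2-methoxy-4-(trifluoroacetoxy)phenoxy]phenyl trifluoroacetate (bis(trifluoroacetate) of 5, not isolated) | CC(=O)c1cc(Oc2ccc(C(C)=O)c(OC(=O)C(F)(F)F)c2)c(OC)cc1OC(=O)C(F)(F)F | intermediate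
5 | 1-[5-(4-acetyl-3-hydroxyphenoxy)-2-hydroxy-4-methoxyphenyl]ethan-1-one | CC(=O)c1cc(Oc2ccc(C(C)=O)c(O)c2)c(OC)cc1O | intermediate
6 | 4-hydroxybenzaldehyde | O=Cc1ccc(O)cc1 | starting material
7 | 4-(methoxymethoxy)benzaldehyde | COCOc1ccc(C=O)cc1 | intermediate
8 | (E)-1-[2-hydroxy-5-(3-hydroxy-4-{(E)-3-[4-(methoxymethoxy)phenyl]acryloyl}phenoxy)-4-methoxyphenyl]-3-[4-(methoxymethoxy)phenyl]prop-2-en-1-one | COc1cc(O)c(C(=O)/C=C/c2ccc(OCOC)cc2)cc1Oc1ccc(C(=O)/C=C/c2ccc(OCOC)cc2)c(O)c1 | intermediate
9 | (E)-1-[2-hydroxy-5-(3-hydroxy-4-[(E)-3-(4-hydroxyphenyl)acryloyl]phenoxy)-4-methoxyphenyl]-3-(4-hydroxyphenyl)prop-2-en-1-one | COc1cc(O)c(C(=O)/C=C/c2ccc(O)cc2)cc1Oc1ccc(C(=O)/C=C/c2ccc(O)cc2)c(O)c1 | target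

## Step count and risk assessment

Total step count: 5. Longest linear sequence: 4 steps (1 → 3 → 5 → 8 → 9); step 3 is a one-step side branch that supplies the aldehyde 7.

**Step 2 (key step).** The most likely failure is loss of chemoselectivity under the strongly oxidising, acidic medium. Single-electron oxidation of the dialkoxy-substituted ring A by persulfate would lead to coupling or degradation. A second ortho oxidation on ring C, or stalling after only one of the two rings has reacted, are also possible, because the two ketones differ in electron density and need not react at the same rate. The fallback changes the directing group and the oxidant. It sets out from 3, which would be converted with hydroxylamine hydrochloride and NaOAc in ethanol into the (E,E)-bis-oxime F1. F1 would be acetylated in situ in AcOH/Ac2O and oxidised with Pd(OAc)2 and PhI(OAc)2 at about 100 °C, where the nitrogen donors form the palladacycles more readily and the medium is far less oxidising toward the arene, to give the bis(O-acetyl oxime) diacetate F2. Methanolysis with K2CO3 in MeOH would strip the four acetyl groups to the dihydroxy bis-oxime F3, and NaHSO3 in aqueous ethanol at 80 °C would hydrolyse the oximes, returning to the route at 5.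

**Step 4.** The concern is incomplete double condensation: each ketone sits beside a phenoxide, which lowers enolate concentration, and the potassium salt of the mono-condensed material may precipitate. On long reaction times base-induced oxa-Michael closure to flavanones and Cannizzaro consumption of the aldehyde would also compete. The fallback removes the phenoxides before the condensation. It sets out from 5, which would be converted with MOMCl and NaH in DMF into the bis(methoxymethyl) ether F4. Condensation of F4 with 7 (KOH, EtOH) can no longer cyclise and should be faster, giving the tetrakis(methoxymethyl) ether F5. Acidic methanol would then remove all four acetals in one operation, so that this detour rejoins the route at 9.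

**Step 5.** The risk is acid-catalysed ring closure of one or both 2'-hydroxychalcones to flavanones competing with acetal cleavage, or incomplete removal of the second MOM group if the acid is kept mild enough to prevent this. The fallback avoids acid altogether by changing the protecting group. It sets out from 5 and uses 4-(allyloxy)benzaldehyde F6, made from 6 with allyl bromide and K2CO3 in acetone. Claisen–Schmidt condensation of 5 with F6 (KOH, EtOH) would give the bis(allyl ether) F7, and Pd(PPh3)4 with K2CO3 in methanol at room temperature would cleave the aryl allyl ethers through a π-allyl complex of zerovalent palladium under near-neutral conditions, coming back to the route at 9.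

## Further compounds

F1 | step 2 | (E,E)-bis-oxime of 3, 1-{3-[4-(1-(hydroxyimino)ethyl)phenoxy]-4-methoxyphenyl}ethan-1-one oxime | C/C(=N\O)c1ccc(OC)c(Oc2ccc(/C(C)=N/O)cc2)c1
F2 | step 2 | bis(O-acetyl oxime) of the diacetate of 5 | C/C(=N\OC(C)=O)c1cc(Oc2ccc(/C(C)=N/OC(C)=O)c(OC(C)=O)c2)c(OC)cc1OC(C)=O
F3 | step 2 | (E,E)-bis-oxime of 5 | C/C(=N\O)c1cc(Oc2ccc(/C(C)=N/O)c(O)c2)c(OC)cc1O
F4 | step 4 | bis(methoxymethyl) ether of 5, 1-{5-[4-acetyl-3-(methoxymethoxy)phenoxy]-4-methoxy-2-(methoxymethoxy)phenyl}ethan-1-one | CC(=O)c1cc(Oc2ccc(C(C)=O)c(OCOC)c2)c(OC)cc1OCOC
F5 | step 4 | tetrakis(methoxymethyl) ether of 9 | COc1cc(OCOC)c(C(=O)/C=C/c2ccc(OCOC)cc2)cc1Oc1ccc(C(=O)/C=C/c2ccc(OCOC)cc2)c(OCOC)c1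
F6 | step 5 | 4-(allyloxy)benzaldehyde | C=CCOc1ccc(C=O)cc1
F7 | step 5 | bis(allyl ether) of 9 at the ring B and ring D phenols | COc1cc(O)c(C(=O)/C=C/c2ccc(OCC=C)cc2)cc1Oc1ccc(C(=O)/C=C/c2ccc(OCC=C)cc2)c(O)c1
A1 | alternative 1 | pentacarbonyl[(aryloxy)(1-methoxyvinyl)carbene]chromium, aryl = 3-(methoxymethoxy)-4-{(E)-3-[4-(methoxymethoxy)phenyl]acryloyl}phenyl | C=C(OC)C(Oc1ccc(C(=O)/C=C/c2ccc(OCOC)cc2)c(OCOC)c1)=[Cr](=C=O)(=C=O)(=C=O)(=C=O)=C=O
A2 | alternative 1 | tert-butyldimethylsilyl ether of (E)-1-[4-(methoxymethoxy)phenyl]pent-1-en-4-yn-3-ol (racemic) | C#CC(O[Si](C)(C)C(C)(C)C)/C=C/c1ccc(OCOC)cc1
A3 | alternative 1 | ring A phenol with the ring A side chain as the silyl-protected allylic alcohol (racemic at the carbinol carbon) | COc1cc(O)c(C(O[Si](C)(C)C(C)(C)C)/C=C/c2ccc(OCOC)cc2)cc1Oc1ccc(C(=O)/C=C/c2ccc(OCOC)cc2)c(OCOC)c1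
A4 | alternative 2 | 5-(4-formyl-3-hydroxyphenoxy)-2-hydroxy-4-methoxybenzaldehyde | COc1cc(O)c(C=O)cc1Oc1ccc(C=O)c(O)c1
A5 | alternative 2 | 4-ethynylphenyl acetate | C#Cc1ccc(OC(C)=O)cc1
A6 | alternative 2 | diacetate of 9 at the ring B and ring D phenols | COc1cc(O)c(C(=O)/C=C/c2ccc(OC(C)=O)cc2)cc1Oc1ccc(C(=O)/C=C/c2ccc(OC(C)=O)cc2)c(O)c1
A7 | alternative 3 | 1-methoxy-1-(trimethylsilyloxy)-3-aryloxybuta-1,3-diene, aryl = 2-methoxy-4-(methoxymethoxy)-5-(2-methyl-1,3-dioxolan-2-yl)phenyl (ketene acetal geometry not defined) | C=C(Oc1cc(C2(C)OCCO2)c(OCOC)cc1OC)C=C(OC)O[Si](C)(C)C
A8 | alternative 3 | (E)-1-[4-(methoxymethoxy)phenyl]pent-1-en-4-yn-3-one | C#CC(=O)/C=C/c1ccc(OCOC)cc1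
A9 | alternative 3 | ring C chalcone diaryl ether with ring A as the MOM-protected, ketal-masked acetophenone | COCOc1ccc(/C=C/C(=O)c2ccc(Oc3cc(C4(C)OCCO4)c(OCOC)cc3OC)cc2O)cc1
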